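**Plan**

1. Ring numbering used here: dienone ring C1(=O), C2(butanoyl), C3(OH), C4(CH3, prenyl), C5(OH), C6(CH2Ar). The retrosynthesis cuts the C6–CH2 bridge bond first, then the ring bonds C5–C6 and C2–C3.
2. Enabling feature: C4 lies between the two oxygenated ring carbons C3 and C5, so C3–C4–C5 is a 2-methyl-2-prenylmalonyl unit and C6–C1(=O)–C2–C(=O)C3H7 is heptane-2,4-dione. C4 is stereogenic only because C3 and C5 have different neighbours, which is the CO2Me/CO2H difference of a malonic half-ester.
3. Forward: the "dearomatised" ring is built, not made by dearomatisation: prochiral malonate 3 → esterase half-ester 4 → acid chloride 5 → one-pot γ-acylation/Claisen [3+3] closure with the dianion of heptane-2,4-dione → ring 9. The quaternary C4 blocks the aldol mode.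
4. Aromatic half: the formyl carbon of 2,4,6-trihydroxybenzaldehyde becomes the bridge; O-methylation and C-butanoylation pass through mirror-symmetric intermediates. Rings 9 and 12 are joined by a reductive Knoevenagel coupling without protecting groups.
5. Stereochemistry: the single stereocentre C4 is set by the enzyme in step 2, and no bond to it is made or broken afterwards. Step 4 translates "which carboxyl was hydrolysed" into "which side carries the butanoyl group".

Key step: step 4

Assumption: the esterase is taken to hydrolyse the pro-S ester group of 3, which gives (R)-4; the opposite or a weak preference is covered by the fallback to step 2.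
Remark: the enolised tricarbonyl rings are drawn as one tautomer; the CIP letter of the quaternary carbon changes with tautomer and derivative (R in 4, 8, 9, 14; S in 5 and 13), while its spatial arrangement, given by the SMILES, is the same throughout.

**Route**

Step 1
Reactants: 1 dimethyl 2-methylpropanedioate; 2 1-bromo-3-methylbut-2-ene (prenyl bromide)
Product: 3 dimethyl 2-methyl-2-(3-methylbut-2-en-1-yl)propanedioate
Conditions: NaH (1.05 equiv), THF, 0 °C; then 2, rt
Reagents that add atoms: none
Why: Malonic ester alkylation (SN2) in which the sodium enolate of 1 attacks the unhindered primary carbon of prenyl bromide, giving the linear prenyl group and a prochiral quaternary carbon (no stereocentre yet, since the two CO2Me groups are enantiotopic).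

Step 2
Reactants: 3 dimethyl 2-methyl-2-(3-methylbut-2-en-1-yl)propanedioate
Product: 4 (R)-3-methoxy-2-methyl-2-(3-methylbut-2-en-1-yl)-3-oxopropanoic acid
Conditions: pig liver esterase, 0.1 M phosphate buffer pH 7.5/DMSO 9:1, 25 °C, pH-stat (1 M NaOH); then 1 M HCl to pH 2, EtOAc; optical purity raised if needed by crystallisation of an ammonium salt
Reagents that add atoms: water, O
Why: Enzymatic desymmetrisation by a carboxylesterase (serine hydrolase, EC 3.1.1.1), which binds the prochiral diester so that only one of the two enantiotopic CO2Me groups reaches the catalytic serine and thereby sets the configuration of the quaternary carbon (future C4); hydrolysis should stop at the half-ester because the carboxylate is no longer a substrate.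

Step 3
Reactants: 4 (R)-3-methoxy-2-methyl-2-(3-methylbut-2-en-1-yl)-3-oxopropanoic acid
Product: 5 methyl (S)-3-chloro-2-methyl-2-(3-methylbut-2-en-1-yl)-3-oxopropanoate
Conditions: 1-chloro-N,N,2-trimethylprop-1-en-1-amine (1.1 equiv), CH2Cl2, 0 °C → rt; concentrate, use crude
Reagents that add atoms: 1-chloro-N,N,2-trimethylprop-1-en-1-amine, CC(C)=C(Cl)N(C)C
Why: Acid chloride formation with an α-chloroenamine under neutral conditions, so that no HCl is available to add to the trisubstituted alkene or to trigger lactonisation; the quaternary centre has no α-hydrogen and cannot racemise through a ketene or enol.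

Step 4
Reactants: 5 methyl (S)-3-chloro-2-methyl-2-(3-methylbut-2-en-1-yl)-3-oxopropanoate; 6 heptane-2,4-dione
Product: 9 (R)-2-butanoyl-3,5-dihydroxy-4-methyl-4-(3-methylbut-2-en-1-yl)cyclohexa-2,5-dien-1-one, via heptanedione dianion 7 (not isolated), via triketo ester 8 (not isolated)
Conditions: 6 (2.1 equiv), LDA (4.2 equiv), THF, 0 °C; add 5, −78 °C → rt; then 60 °C; 1 M HCl work-up, product extracted into aq. NaHCO3 and re-acidified
Reagents that add atoms: none
Why: The terminal carbanion of bis-enolate 7 attacks the acid chloride of 5 (γ-acylation), a second equivalent of 7 deprotonates the new 1,3,5-triketone to the dianion of 8, and on warming C6 of 8 (between C5=O and C7=O) adds to the ester carbon C1 and expels methoxide (Dieckmann-type Claisen condensation), which forms the ring bonds C5–C6 and C2–C3 of 9 in one flask. The closest known reaction types are the terminal acylation of β-diketone dianions and the Claisen cyclisation of 3,5,7-trioxo esters to acylphloroglucinols, here stopped at the non-aromatic stage by the quaternary carbon. The one ring closes in the 6-(enolexo)-exo-trig mode; the competing aldol mode of such polyketide chains is shut off because C2 of 8 carries no hydrogen, and O-closure to a pyranone is reversible under the methoxide set free whereas the C-closed product leaves the equilibrium as its stabilised enolate. No stereocentre is created: the quaternary carbon keeps its configuration because no bond to it is made or broken and it has no α-hydrogen, and its sense in 9 is fixed by the order of events, the acid-derived carbonyl becoming C5 (next to C6–H) and the ester-derived carbonyl becoming C3 (next to the butanoyl-bearing C2). The step needs the second deprotonation of 6 at CH3 rather than at C5H2, secured by the kinetic preference of LDA for the less substituted terminus, and attack at COCl before CO2Me, secured by the reactivity gap between the two acyl groups at −78 °C. Retro-Claisen cleavage of the non-enolisable β-keto ester, the only path back to achiral material, is suppressed because C3 of 8 is part of an enolate throughout.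

Step 5
Reactants: 10 2,4,6-trihydroxybenzaldehyde
Product: 11 2,6-dihydroxy-4-methoxybenzaldehyde
Conditions: Me2SO4 (1.0 equiv), K2CO3 (1.0 equiv), acetone, 0 °C → rt
Reagents that add atoms: dimethyl sulfate, COS(=O)(=O)OC
Why: Williamson O-methylation, selective because the 4-OH is the only hydroxyl not held in a hydrogen bond to the formyl group and is the most acidic (para to CHO), so one equivalent of weak base and methylating agent should alkylate it alone and keep the ring mirror-symmetric.

Step 6
Reactants: 11 2,6-dihydroxy-4-methoxybenzaldehyde
Product: 12 3-butanoyl-2,6-dihydroxy-4-methoxybenzaldehyde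
Conditions: butanoic anhydride (1.5 equiv), BF3·OEt2 (3 equiv), 1,4-dioxane, 70 °C; then MeOH–H2O, 60 °C
Reagents that add atoms: butanoic anhydride, CCCC(=O)OC(=O)CCC
Why: Friedel–Crafts C-acylation of a phloroglucinol derivative (O-acylation/Fries pathway under BF3), in which C3 and C5 of 11 are equivalent by symmetry and activated by three oxygen substituents, so only one mono-acylation product is possible; BF3 is chosen because it should not cleave the methyl ether ortho to the new ketone.

Step 7
Reactants: 9 (R)-2-butanoyl-3,5-dihydroxy-4-methyl-4-(3-methylbut-2-en-1-yl)cyclohexa-2,5-dien-1-one; 12 3-butanoyl-2,6-dihydroxy-4-methoxybenzaldehyde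
Product: 14 (R)-2-butanoyl-6-[(3-butanoyl-2,6-dihydroxy-4-methoxyphenyl)methyl]-3,5-dihydroxy-4-methyl-4-(3-methylbut-2-en-1-yl)cyclohexa-2,5-dien-1-one, via arylidene trione 13 (not isolated)
Conditions: L-proline (20 mol%), Hantzsch ester (diethyl 2,6-dimethyl-1,4-dihydropyridine-3,5-dicarboxylate, 1.2 equiv), EtOH/CH2Cl2, 25–40 °C, N2
Reagents that add atoms: none
Why: Three-component reductive alkylation of a cyclic 1,3-dicarbonyl compound (Knoevenagel condensation, then conjugate transfer hydrogenation from the Hantzsch ester), in which C6 is the only C–H acidic ring carbon of 9 and the bridging carbon is already bonded to the arene between its two hydroxyl groups, so the regiochemistry of both halves is fixed, while C4, the prenyl alkene and both ketones are untouched by the hydride donor.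

**Compound list**

1 | dimethyl 2-methylpropanedioate | COC(=O)C(C)C(=O)OC | starting material
2 | 1-bromo-3-methylbut-2-ene | CC(C)=CCBr | starting material
3 | dimethyl 2-methyl-2-(3-methylbut-2-en-1-yl)propanedioate | COC(=O)C(C)(CC=C(C)C)C(=O)OC | intermediate
4 | (R)-3-methoxy-2-methyl-2-(3-methylbut-2-en-1-yl)-3-oxopropanoic acid | COC(=O)[C@](C)(CC=C(C)C)C(=O)O | intermediate
5 | methyl (S)-3-chloro-2-methyl-2-(3-methylbut-2-en-1-yl)-3-oxopropanoate | COC(=O)[C@](C)(CC=C(C)C)C(Cl)=O | intermediate
6 | heptane-2,4-dione | CC(=O)CC(=O)CCC | starting material
7 | dilithium hepta-1,3-diene-2,4-diolate | [Li+].[Li+].C=C([O-])C=C([O-])CCC | intermediate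
8 | methyl (R)-2-methyl-2-(3-methylbut-2-en-1-yl)-3,5,7-trioxodecanoate | COC(=O)[C@](C)(CC=C(C)C)C(=O)CC(=O)CC(=O)CCC | intermediate
9 | (R)-2-butanoyl-3,5-dihydroxy-4-methyl-4-(3-methylbut-2-en-1-yl)cyclohexa-2,5-dien-1-one | CCCC(=O)C1=C(O)[C@](C)(CC=C(C)C)C(O)=CC1=O | intermediate
10 | 2,4,6-trihydroxybenzaldehyde | O=Cc1c(O)cc(O)cc1O | starting material
11 | 2,6-dihydroxy-4-methoxybenzaldehyde | COc1cc(O)c(C=O)c(O)c1 | intermediate
12 | 3-butanoyl-2,6-dihydroxy-4-methoxybenzaldehyde | CCCC(=O)c1c(OC)cc(O)c(C=O)c1O | intermediate
13 | (S)-2-butanoyl-6-[(3-butanoyl-2,6-dihydroxy-4-methoxyphenyl)methylidene]-3-hydroxy-4-methyl-4-(3-methylbut-2-en-1-yl)cyclohex-2-ene-1,5-dione (alkene geometry not defined) | CCCC(=O)C1=C(O)[C@](C)(CC=C(C)C)C(=O)C(=Cc2c(O)cc(OC)c(C(=O)CCC)c2O)C1=O | intermediate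
14 | (R)-2-butanoyl-6-[(3-butanoyl-2,6-dihydroxy-4-methoxyphenyl)methyl]-3,5-dihydroxy-4-methyl-4-(3-methylbut-2-en-1-yl)cyclohexa-2,5-dien-1-one | CCCC(=O)C1=C(O)[C@](C)(CC=C(C)C)C(O)=C(Cc2c(O)cc(OC)c(C(=O)CCC)c2O)C1=O | target

**Step count and risks**

Total step count: 7. Longest linear sequence: 5 (steps 1, 2, 3, 4, 7).

Steps most likely to fail:

Step 4. The second deprotonation of 6 may not be selective for the methyl terminus, the acid chloride may acylate the dianion on oxygen or twice, and the closure onto the hindered ester may be slow. The fallback sets out from 5 and returns at 9 by way of isolated 8, and it fixes the regiochemistry by structure instead of by kinetic deprotonation. Compound 5 is added to the lithium enolate of acetone (LiHMDS, THF, −78 °C, two equivalents of enolate) to give methyl (R)-2-methyl-2-(3-methylbut-2-en-1-yl)-3,5-dioxohexanoate F1, a β-diketone with a single enolisable terminus. Soft bis-silylation (TMSOTf, Et3N, Et2O, 0 °C) should give methyl (R)-2-methyl-2-(3-methylbut-2-en-1-yl)-3,5-bis(trimethylsilyloxy)hexa-3,5-dienoate F2 without a free terminal carbanion, which could otherwise close onto the ester too early and give an achiral trione. Mukaiyama-type γ-acylation of F2 with butanoyl chloride (CH2Cl2, −78 °C → rt, aqueous work-up) gives 8, which is isolated and cyclised under thermodynamic conditions (NaOMe, MeOH, reflux) to 9.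

Step 2. The enzyme may discriminate the enantiotopic ester groups poorly, because methyl versus prenyl lies in the size range where the preference of this esterase can invert, or it may favour the other group. The fallback sets out from 3 and returns at 4 by classical resolution instead of enzymatic desymmetrisation. Mono-saponification of 3 (KOH, 1.0 equiv, MeOH, rt) gives racemic 3-methoxy-2-methyl-2-(3-methylbut-2-en-1-yl)-3-oxopropanoic acid F3. This is combined with (S)-1-phenylethylamine, and the diastereomeric salt of the (R)-acid, (S)-1-phenylethylammonium (R)-3-methoxy-2-methyl-2-(3-methylbut-2-en-1-yl)-3-oxopropanoate F4, is separated by fractional crystallisation and acidified (cold 1 M HCl) to 4. The acid left in the other fraction is re-methylated (MeI, K2CO3) to achiral 3 and recycled.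

Step 6. The Lewis acid may promote self-condensation between the formyl group and the electron-rich ring, loss of the formyl group, or acylation that stops at oxygen. The fallback sets out from 11 and returns at 12, and it replaces electrophilic substitution by directed ortho-metalation. Compound 11 is protected (MOMCl, iPr2NEt, CH2Cl2) as 4-methoxy-2,6-bis(methoxymethoxy)benzaldehyde F5. The aldehyde is masked in the flask as an α-amino alkoxide (lithium N,N,N'-trimethylethylenediamide, THF, −20 °C), the ring is lithiated with n-BuLi at the only free position type, between OMOM and OMe, and the aryllithium is quenched with N-methoxy-N-methylbutanamide. Aqueous acid work-up gives 3-butanoyl-4-methoxy-2,6-bis(methoxymethoxy)benzaldehyde F6. Removal of the MOM groups (HCl, MeOH, 40 °C) gives 12.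

**Further compounds**

F1 | step 4 | methyl (R)-2-methyl-2-(3-methylbut-2-en-1-yl)-3,5-dioxohexanoate | COC(=O)[C@](C)(CC=C(C)C)C(=O)CC(C)=O
F2 | step 4 | methyl (R)-2-methyl-2-(3-methylbut-2-en-1-yl)-3,5-bis(trimethylsilyloxy)hexa-3,5-dienoate | COC(=O)[C@](C)(CC=C(C)C)C(O[Si](C)(C)C)=CC(=C)O[Si](C)(C)C
F3 | step 2 | racemic 3-methoxy-2-methyl-2-(3-methylbut-2-en-1-yl)-3-oxopropanoic acid | COC(=O)C(C)(CC=C(C)C)C(=O)O
F4 | step 2 | (S)-1-phenylethylammonium (R)-3-methoxy-2-methyl-2-(3-methylbut-2-en-1-yl)-3-oxopropanoate | COC(=O)[C@](C)(CC=C(C)C)C(=O)[O-].C[C@H]([NH3+])c1ccccc1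
F5 | step 6 | 4-methoxy-2,6-bis(methoxymethoxy)benzaldehyde | COCOc1cc(OC)cc(OCOC)c1C=O
F6 | step 6 | 3-butanoyl-4-methoxy-2,6-bis(methoxymethoxy)benzaldehyde | CCCC(=O)c1c(OC)cc(OCOC)c(C=O)c1OCOC
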